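The central resorcinol ring carries at C1 the two-carbon bridge (Cα–Cβ) to phenol ring A and at the neighbouring C2 the one-carbon arm C7 to phenol ring B. This ortho pair is cut back to a C1≡C2 aryne and symmetric 1,3-bis(4-methoxyphenyl)propane-1,3-dione: in one operation the aryne inserts into the acyl–CH2 σ-bond, forging C1–Cα and C2–C7 and delivering rings A and B, with Cβ and C7 as ketones that are later reduced to CH2. The aryne precursor is an ortho-silyl aryl triflate (TMS on C2, OTf on C1) already bearing the C3/C5 methoxy groups and the C6 4-methoxybenzyl arm (ring C); all five phenols travel as methyl ethers.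

Key step: step 6

Assumption: the target has no stereogenic element, so it is made as the single achiral compound drawn and no stereocontrol is needed; the structures of the key-step precursor and product were checked against the target and needed no correction.

Step 1
Reactants: 1 2-hydroxy-4,6-dimethoxybenzaldehyde; 2 4-bromoanisole
Product: 4 2-[hydroxy(4-methoxyphenyl)methyl]-3,5-dimethoxyphenol (racemic), via 4-methoxyphenylmagnesium bromide 3 (not isolated)
Conditions: 2 (3.3 equiv), Mg, THF, reflux; then 1, THF, 0 °C → rt; cold aq. NH4Cl; used crude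
Reagents that add atoms: magnesium, [Mg] (present in intermediate 3 only)
Why: Grignard 1,2-addition to the aldehyde, in which the first equivalent is spent on the phenol and the chelated magnesium phenoxide aldehyde still accepts the aryl nucleophile; the carbinol centre forms racemic and is erased in step 2.

Step 2
Reactants: 4 2-[hydroxy(4-methoxyphenyl)methyl]-3,5-dimethoxyphenol
Product: 5 3,5-dimethoxy-2-(4-methoxybenzyl)phenol
Conditions: Et3SiH (4 equiv), TFA (5 equiv), CH2Cl2, −20 → 0 °C, slow addition of 4
Reagents that add atoms: none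
Why: Ionic hydrogenation (Kursanov–Parnes reduction), in which acid ionises the doubly benzylic ortho-hydroxy carbinol to a benzhydryl cation/ortho-quinone methide that takes hydride from the silane, with inverse addition into excess silane keeping Friedel–Crafts capture by the electron-rich ring low.

Step 3
Reactants: 5 3,5-dimethoxy-2-(4-methoxybenzyl)phenol
Product: 6 3,5-dimethoxy-2-(4-methoxybenzyl)phenyl N-isopropylcarbamate
Conditions: i-PrNCO (1.5 equiv), Et3N (0.2 equiv), CH2Cl2, rt
Reagents that add atoms: isopropyl isocyanate, CC(C)N=C=O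
Why: Amine-catalysed addition of the phenol to the isocyanate (carbamoylation) installs a strong ortho-directing group that can later be removed under mild base because it keeps an N–H.

Step 4
Reactants: 6 3,5-dimethoxy-2-(4-methoxybenzyl)phenyl N-isopropylcarbamate
Product: 10 3,5-dimethoxy-2-(4-methoxybenzyl)-6-(trimethylsilyl)phenyl N-isopropylcarbamate, via N-TBS carbamate 7 (not isolated), via ortho-lithiated N-TBS carbamate 8 (not isolated), via N-TBS C-TMS carbamate 9 (not isolated)
Conditions: TBSOTf, TMEDA, Et2O, 0 °C → rt; n-BuLi, TMEDA, −78 °C; TMSCl, −78 °C → rt; cold aq. NaHSO4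
Reagents that add atoms: tert-butyldimethylsilyl triflate, CC(C)(C)[Si](C)(C)OS(=O)(=O)C(F)(F)F (TBS present in 7–9 only); n-butyllithium, [Li]CCCC (lithium present in 8 only); chlorotrimethylsilane, C[Si](C)(C)Cl
Why: Directed ortho-metalation of the carbamate, N-silylated in the flask to mask the N–H and retard the anionic ortho-Fries shift, should occur at the only free ortho position, which lies between the carbamate and a methoxy group (cooperative direction), and the aryllithium is trapped by TMSCl before the labile N–Si bond is hydrolysed on work-up.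

Step 5
Reactants: 10 3,5-dimethoxy-2-(4-methoxybenzyl)-6-(trimethylsilyl)phenyl N-isopropylcarbamate
Product: 12 3,5-dimethoxy-2-(4-methoxybenzyl)-6-(trimethylsilyl)phenyl trifluoromethanesulfonate, via 3,5-dimethoxy-2-(4-methoxybenzyl)-6-(trimethylsilyl)phenol 11 (not isolated)
Conditions: DBU (1.5 equiv), Et2NH (1.2 equiv), MeCN, 40 °C; then PhNTf2 (1.5 equiv), rt
Reagents that add atoms: N-phenylbis(trifluoromethanesulfonimide), O=S(=O)(N(c1ccccc1)S(=O)(=O)C(F)(F)F)C(F)(F)F
Why: E1cB cleavage of the N-monosubstituted carbamate (N–H deprotonation, loss of isocyanate that diethylamine scavenges) frees the phenoxide under conditions that spare the aryl–silicon bond, and the phenoxide is sulfonylated in the same pot by the mild triflyl donor.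

Step 6
Reactants: 12 3,5-dimethoxy-2-(4-methoxybenzyl)-6-(trimethylsilyl)phenyl trifluoromethanesulfonate; 13 1,3-bis(4-methoxyphenyl)propane-1,3-dione
Product: 16 2-[2-(4-methoxybenzoyl)-3,5-dimethoxy-6-(4-methoxybenzyl)phenyl]-1-(4-methoxyphenyl)ethanone, via 3,5-dimethoxy-6-(4-methoxybenzyl)benzyne 14 (not isolated), via benzocyclobutenoxide anion 15 (not isolated)
Conditions: 13 (1.5 equiv), CsF (3 equiv), MeCN, 80 °C; aq. NH4Cl
Reagents that add atoms: none
Why: Fluoride attacks the silicon on C2, the aryl anion expels triflate from C1 and the strained C1≡C2 aryne 14 forms slowly in the presence of the caesium enolate of 13, whose central carbon adds to C1; the aryl anion left on C2 closes onto the adjacent aroyl carbonyl (4-exo-trig) to the benzocyclobutenoxide 15, and retro-aldol-type opening of the strained ring shifts the aroyl group to C2 and leaves a C1–CH enolate that excess 13 protonates. This is the aryne acyl-alkylation, the known formal insertion of arynes into the C–C σ-bond of β-dicarbonyl compounds, 1,3-diketones included. No ring survives in the product (the four-membered ring is transient) and no stereocentre is created. The step needs regioselective addition to the unsymmetrical aryne: the C3 methoxy group withdraws inductively, distorts the aryne and stabilises negative charge at C2, so the nucleophile should bond to the distal C1 although C1 is flanked by the C6 benzylic CH2, as it does with other 3-alkoxyarynes. Because 13 is symmetric either carbonyl gives the same product, and using 13 in excess both supplies the proton for the product enolate and suppresses a second arylation at its acidic CH2.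

Step 7
Reactants: 16 2-[2-(4-methoxybenzoyl)-3,5-dimethoxy-6-(4-methoxybenzyl)phenyl]-1-(4-methoxyphenyl)ethanone
Product: 17 1,5-dimethoxy-2,4-bis(4-methoxybenzyl)-3-[2-(4-methoxyphenyl)ethyl]benzene
Conditions: Et3SiH (10 equiv), TFA/CH2Cl2 (1:1), 0 → 40 °C
Reagents that add atoms: none
Why: Ionic hydrogenation (Kursanov–Parnes reduction) of two electron-rich aryl ketones, in which each protonated carbonyl takes hydride, the resulting 4-methoxybenzylic alcohol ionises to a stabilised cation that takes a second hydride, and any benzopyrylium, isochromene or isochroman formed by acid-induced cyclisation of the 1,5-diketone should drain to the same product because every C–O bond in those species is 4-methoxybenzylic; the aryl methyl ethers are inert.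

Step 8
Reactants: 17 1,5-dimethoxy-2,4-bis(4-methoxybenzyl)-3-[2-(4-methoxyphenyl)ethyl]benzene
Product: 18 4,6-bis(4-hydroxybenzyl)-5-[2-(4-hydroxyphenyl)ethyl]benzene-1,3-diol
Conditions: BBr3 (10 equiv), CH2Cl2, −78 °C → rt; ice water
Reagents that add atoms: none
Why: Lewis-acid-mediated aryl methyl ether cleavage (boron coordinates each ether oxygen and bromide removes the methyl group by SN2) should free all five phenols of a substrate that carries no other reactive function.

Compound list
1 | 2-hydroxy-4,6-dimethoxybenzaldehyde | COc1cc(O)c(C=O)c(OC)c1 | starting material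
2 | 4-bromoanisole | COc1ccc(Br)cc1 | starting material
3 | 4-methoxyphenylmagnesium bromide | COc1ccc([Mg]Br)cc1 | intermediate (not isolated)
4 | 2-[hydroxy(4-methoxyphenyl)methyl]-3,5-dimethoxyphenol (racemic) | COc1ccc(C(O)c2c(O)cc(OC)cc2OC)cc1 | intermediate
5 | 3,5-dimethoxy-2-(4-methoxybenzyl)phenol | COc1ccc(Cc2c(O)cc(OC)cc2OC)cc1 | intermediate
6 | 3,5-dimethoxy-2-(4-methoxybenzyl)phenyl N-isopropylcarbamate | COc1ccc(Cc2c(OC(=O)NC(C)C)cc(OC)cc2OC)cc1 | intermediate
7 | 3,5-dimethoxy-2-(4-methoxybenzyl)phenyl N-(tert-butyldimethylsilyl)-N-isopropylcarbamate | COc1ccc(Cc2c(OC(=O)N(C(C)C)[Si](C)(C)C(C)(C)C)cc(OC)cc2OC)cc1 | intermediate (not isolated)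
8 | 6-lithio derivative of 7 (lithium on the ring carbon between the carbamate and a methoxy group) | COc1ccc(Cc2c(OC(=O)N(C(C)C)[Si](C)(C)C(C)(C)C)c([Li])c(OC)cc2OC)cc1 | intermediate (not isolated)
9 | 3,5-dimethoxy-2-(4-methoxybenzyl)-6-(trimethylsilyl)phenyl N-(tert-butyldimethylsilyl)-N-isopropylcarbamate | COc1ccc(Cc2c(OC(=O)N(C(C)C)[Si](C)(C)C(C)(C)C)c([Si](C)(C)C)c(OC)cc2OC)cc1 | intermediate (not isolated)
10 | 3,5-dimethoxy-2-(4-methoxybenzyl)-6-(trimethylsilyl)phenyl N-isopropylcarbamate | COc1ccc(Cc2c(OC(=O)NC(C)C)c([Si](C)(C)C)c(OC)cc2OC)cc1 | intermediate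
11 | 3,5-dimethoxy-2-(4-methoxybenzyl)-6-(trimethylsilyl)phenol (present as its DBU salt) | COc1ccc(Cc2c(O)c([Si](C)(C)C)c(OC)cc2OC)cc1 | intermediate (not isolated)
12 | 3,5-dimethoxy-2-(4-methoxybenzyl)-6-(trimethylsilyl)phenyl trifluoromethanesulfonate | COc1cc(OC)c([Si](C)(C)C)c(OS(=O)(=O)C(F)(F)F)c1Cc1ccc(OC)cc1 | intermediate (key-step precursor)
13 | 1,3-bis(4-methoxyphenyl)propane-1,3-dione | COc1ccc(C(=O)CC(=O)c2ccc(OC)cc2)cc1 | starting material
14 | 3,5-dimethoxy-6-(4-methoxybenzyl)benzyne (1,2-didehydrobenzene, triple bond C1–C2) | COC1=CC(OC)=C(Cc2ccc(OC)cc2)C#C1 | intermediate (not isolated)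
15 | benzocyclobutenoxide anion: the four-membered ring is fused at C1–C2 and holds a CH carrying a 4-methoxybenzoyl group (on C1) and a C(O−)(4-methoxyphenyl) carbon (on C2); configuration immaterial, as both centres vanish on ring opening | COc1ccc(C(=O)C2c3c(Cc4ccc(OC)cc4)c(OC)cc(OC)c3C2([O-])c2ccc(OC)cc2)cc1 | intermediate (not isolated)
16 | 2-[2-(4-methoxybenzoyl)-3,5-dimethoxy-6-(4-methoxybenzyl)phenyl]-1-(4-methoxyphenyl)ethanone | COc1ccc(C(=O)Cc2c(Cc3ccc(OC)cc3)c(OC)cc(OC)c2C(=O)c2ccc(OC)cc2)cc1 | intermediate (key-step product)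
17 | 1,5-dimethoxy-2,4-bis(4-methoxybenzyl)-3-[2-(4-methoxyphenyl)ethyl]benzene | COc1ccc(CCc2c(Cc3ccc(OC)cc3)c(OC)cc(OC)c2Cc2ccc(OC)cc2)cc1 | intermediate
18 | 4,6-bis(4-hydroxybenzyl)-5-[2-(4-hydroxyphenyl)ethyl]benzene-1,3-diol (achiral) | Oc1ccc(CCc2c(Cc3ccc(O)cc3)c(O)cc(O)c2Cc2ccc(O)cc2)cc1 | target

Total step count: 8. Longest linear sequence: 8 steps (1 → 18); 13 is purchased.

Steps most likely to fail

Step 6. The enolate may add at the wrong aryne terminus because the C6 benzyl group shields C1. The aryl anion may be protonated before it closes onto the ketone, which gives plain α-arylation. The acidic methylene of the product may be arylated a second time. The fallback sets out from 5 and comes back at 17. It gives up the aryne and uses the phenol oxygen of 5, which sits on C1, as a cross-coupling handle. Magnesium-mediated ortho-formylation of 5 (MgCl2, Et3N, paraformaldehyde, MeCN, reflux) should give 2-hydroxy-4,6-dimethoxy-3-(4-methoxybenzyl)benzaldehyde F1. Addition of the Grignard reagent 3 should give 2-[hydroxy(4-methoxyphenyl)methyl]-3,5-dimethoxy-6-(4-methoxybenzyl)phenol F2. Et3SiH/TFA should reduce this to 3,5-dimethoxy-2,6-bis(4-methoxybenzyl)phenol F3, and Tf2O/pyridine should convert it into 3,5-dimethoxy-2,6-bis(4-methoxybenzyl)phenyl trifluoromethanesulfonate F4. B-alkyl Suzuki–Miyaura coupling with 9-[2-(4-methoxyphenyl)ethyl]-9-borabicyclo[3.3.1]nonane F5, made in the flask from 4-methoxystyrene and 9-BBN-H, under Pd(OAc)2/SPhos, K3PO4, THF/H2O, 65 °C should then give 17.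

Step 7. Acid may divert the 1,5-diketone into benzopyrylium and isochroman species that stall short of full deoxygenation. The benzylic cations may also be captured by the electron-rich rings (Friedel–Crafts) or lose a 4-methoxybenzyl group. The fallback sets out from 16 and comes back at 17. Reduction with NaBH4 (THF/MeOH, 0 °C → rt) should give 2-[2-[hydroxy(4-methoxyphenyl)methyl]-3,5-dimethoxy-6-(4-methoxybenzyl)phenyl]-1-(4-methoxyphenyl)ethanol F6 as a mixture of diastereomers whose centres are erased next. Catalytic hydrogenolysis of both benzylic C–O bonds (H2, Pd/C, EtOAc/AcOH, cat. HClO4) should then give 17 without free carbocations in solution.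

Step 4. The base may deprotonate the doubly benzylic CH2 next to the carbamate (lateral metalation followed by carbamoyl transfer). It may also metalate the ring position between the two methoxy groups. The fallback sets out from 5 and comes back at 12. It replaces deprotonation by halogen–metal exchange. Amine-catalysed ortho-bromination of 5 (NBS, cat. i-Pr2NH, CH2Cl2, −78 → 0 °C) should give 2-bromo-3,5-dimethoxy-6-(4-methoxybenzyl)phenol F7. O-Silylation (HMDS, THF, 70 °C) should give [2-bromo-3,5-dimethoxy-6-(4-methoxybenzyl)phenoxy]trimethylsilane F8. Bromine–lithium exchange with n-BuLi (THF, −100 → −78 °C) should trigger the O→C silyl shift (retro-Brook rearrangement) to lithium 3,5-dimethoxy-2-(4-methoxybenzyl)-6-(trimethylsilyl)phenoxide F9, which Tf2O should trap to give 12.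

Further compounds
F1 | step 6 | 2-hydroxy-4,6-dimethoxy-3-(4-methoxybenzyl)benzaldehyde | COc1ccc(Cc2c(O)c(C=O)c(OC)cc2OC)cc1
F2 | step 6 | 2-[hydroxy(4-methoxyphenyl)methyl]-3,5-dimethoxy-6-(4-methoxybenzyl)phenol (racemic) | COc1ccc(Cc2c(O)c(C(O)c3ccc(OC)cc3)c(OC)cc2OC)cc1
F3 | step 6 | 3,5-dimethoxy-2,6-bis(4-methoxybenzyl)phenol | COc1ccc(Cc2c(O)c(Cc3ccc(OC)cc3)c(OC)cc2OC)cc1
F4 | step 6 | 3,5-dimethoxy-2,6-bis(4-methoxybenzyl)phenyl trifluoromethanesulfonate | COc1ccc(Cc2c(OS(=O)(=O)C(F)(F)F)c(Cc3ccc(OC)cc3)c(OC)cc2OC)cc1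
F5 | step 6 | 9-[2-(4-methoxyphenyl)ethyl]-9-borabicyclo[3.3.1]nonane | COc1ccc(CCB2C3CCCC2CCC3)cc1
F6 | step 7 | 2-[2-[hydroxy(4-methoxyphenyl)methyl]-3,5-dimethoxy-6-(4-methoxybenzyl)phenyl]-1-(4-methoxyphenyl)ethanol (mixture of diastereomers) | COc1ccc(C(O)Cc2c(Cc3ccc(OC)cc3)c(OC)cc(OC)c2C(O)c2ccc(OC)cc2)cc1
F7 | step 4 | 2-bromo-3,5-dimethoxy-6-(4-methoxybenzyl)phenol | COc1ccc(Cc2c(O)c(Br)c(OC)cc2OC)cc1
F8 | step 4 | [2-bromo-3,5-dimethoxy-6-(4-methoxybenzyl)phenoxy]trimethylsilane | COc1ccc(Cc2c(O[Si](C)(C)C)c(Br)c(OC)cc2OC)cc1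
F9 | step 4 | lithium 3,5-dimethoxy-2-(4-methoxybenzyl)-6-(trimethylsilyl)phenoxide | [Li+].[O-]c1c(Cc2ccc(OC)cc2)c(OC)cc(OC)c1[Si](C)(C)C
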